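What is left of the starting material in the green run at 10.0 d? 1.1%, and 0% at 20.0 d.

| flask | starting material | reagent in the second phase | remark | time | volume of the second phase over the first |
|---|---|---|---|---|---|
| ochre | 0.074 M | 0.052 M | run made earlier |  |  |
| red | 0.074 M | 0.12 M | run made earlier |  |  |
| green | 0.037 M | 0.0777 M | run made earlier |  |  |
| flask | 0.074 M | 0.0777 M |  | 15 d | 2.0 |

| run | time / d | target / % | starting material / % |
|---|---|---|---|
| ochre | 1.67 | 11.5 | 50.2 |
| ochre | 3.00 | 16.6 | 37.2 |
| ochre | 6.00 | 20.2 | 29.0 |
| ochre | 10.0 | 19.8 | 23.3 |
| ochre | 20.0 | 11.6 | 17.9 |
| red | 1.67 | 25.4 | 33.2 |
| red | 3.00 | 33.5 | 19.2 |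
| red | 6.00 | 35.8 | 7.8 |
| red | 10.0 | 29.1 | 2.2 |
| red | 20.0 | 11.3 | 0.9 |
| green | 1.67 | 26.6 | 33.5 |
| green | 3.00 | 33.6 | 18.6 |
| green | 6.00 | 34.4 | 6.1 |
| green | 10.0 | 27.9 | 1.1 |
| green | 20.0 | 9.8 | 0 |

(scatter of a reading: 0.5 percentage points)

- percentages count the starting material that a species holds: one idle adduct counts as two
- target is meant together with its product in the second phase and idle adduct
- in the second phase: reagent in the second phase, product in the second phase; everything else is in the first
- charges count per volume of the first phase; a concentration in a rate is the amount of a species over the volume of its own phase; every rate counts per litre of the first phase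
- on the list of suspects stand: reagent in the reaction phase <-> reagent in the second phase; starting material + reagent in the reaction phase -> target; target <-> product in the second phase; target -> decomposed product; starting material <-> dormant form; starting material + target <-> idle adduct
- the earlier runs hold the two phases in the same ratio of volumes as the flask asked about
- in an amount of target, one idle adduct counts as one target

1. when, up to 15 d, the flask holds most target
2. the amount of target, in percent of the starting material charged, at that time

What does target do in the green run over that stretch? It falls from 27.9% to 9.8%, counted with its forms in the second phase and the idle adduct, with little starting material there to feed it.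

Where is target heading? The list of suspects gives it one exit with no way back, decomposed product, so target is an intermediate and decomposed product is the end state.

How fast is that end approached? Take the logarithm of the ratio of those two green readings and divide by the 10.0 d between them: 0.105 d⁻¹. Call this λ, the late loss constant, the fraction of target lost per day if the feed has stopped. Its half-life is 6.60 d.

Where is the weak spot? The feed may not be quite over. The red run, with 2.2% left at 10.0 d, which is more than green's, gives a smaller 0.0946 d⁻¹, so I read λ as a reading, and a late one.

And how high does the flask go? Its reagent lies 37.8% of the way from ochre to red. Their readings at 6.00 d are 20.2% and 35.8%, so my straight line gives 26.1%, near that time.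

Can the time be trusted? Loosely: ochre moves from 20.2% to 19.8% across 4.00 d.

The forecast, a little above my line, says 27% at 6 d: “The peak is flat, so the time is loose.”

The flask holds most target, 27.3%, at 6.72 d.

    reagent in the reaction phase ⇌ reagent in the second phase, rate k1*([reagent in the reaction phase] - [reagent in the second phase]/K1) per volume of the first phase (partition coefficient = 8.80, kL = 0.00190 min⁻¹)
    starting material + reagent in the reaction phase → target (k = 0.310 M⁻¹ min⁻¹)
    target ⇌ product in the second phase, rate k3*([target] - [product in the second phase]/K3) per volume of the first phase (partition coefficient = 1.50, kL = 5.10 × 10⁻⁴ min⁻¹)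
    target → decomposed product (k = 4.90 × 10⁻⁴ min⁻¹)
    starting material ⇌ dormant form (K = 0.900, k = 2.80 × 10⁻⁴ min⁻¹)
    starting material + target ⇌ idle adduct, settled at all times (K = 38.0 M⁻¹)

The flask still holds 26.8% at 8.40 d. λ goes to work once more on the neighbour flask charged with 0.030 M of starting material and green's reagent. Green, charged with 0.037 M, stands in for it: green's 27.9% at 10.0 d, carried 5.00 d further by λ, gives 16.5%, an estimate for green. At 15.0 d that neighbour, with 0.28% of its starting material left, holds 17.3%.

The numbers in the tables were generated by integration for substances that don't exist; scatter was added.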